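**Retrosynthetic overview**

- The target is an 8-O-4′ neolignan; the last bond made is the C8–O bond to C4′ of ring B, cut by a Mitsunobu disconnection (inversion at C8) into 4-allyl-2,6-dimethoxyphenol and an (R)-1-arylpropan-2-ol with the ring A phenol silylated.
- The (R)-alcohol comes from an (R)-C8 pinacol boronate by stereoretentive C–B oxidation.
- Key disconnection: C8–C9 and C7–C1 (ring A) are formed together in one enantioselective three-component conjunctive coupling of a vinylboronate (C7–C8), methyllithium (C9) and the ring A aryl bromide.
- Feature used: C8 is an oxygen-bearing methine flanked only by methyl C9 and the benzylic CH2 C7 on C1 of guaiacyl ring A, so boron can hold the place of the C8 oxygen.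
- No ring is formed; rings A and B are bought as benzene derivatives and only joined.

Key step: step 2

Assumption: the sense of asymmetric induction is taken to be the same for a migrating methyl as for the documented aryl and primary alkyl groups, which points to the (Rp,Rp) ligand antipode for (R)-6; the configuration would be confirmed at alcohol 7, and the equally available (Sp,Sp) antipode used if the sense proved opposite.

**Route**

Step 1
Reactants: 1 4-bromo-2-methoxyphenol
Product: 2 (4-bromo-2-methoxyphenoxy)triisopropylsilane
Conditions: TIPSCl (1.2 equiv), imidazole (2.5 equiv), DMF, rt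
Reagents that add atoms: triisopropylsilyl chloride, CC(C)[Si](Cl)(C(C)C)C(C)C
Why: Standard silylation of a phenol with a silyl chloride and imidazole; the bulky silyl ether masks the acidic OH from methyllithium and from the later Mitsunobu step and is removable with fluoride.

Step 2
Reactants: 3 vinylboronic acid pinacol ester; 4 methyllithium; 2 (4-bromo-2-methoxyphenoxy)triisopropylsilane
Product: 6 (R)-2-[1-(3-methoxy-4-triisopropylsilyloxyphenyl)propan-2-yl]-4,4,5,5-tetramethyl-1,3,2-dioxaborolane, via lithium methyl(vinyl)pinacolatoborate 5 (not isolated)
Conditions: 3, MeLi 4 (low-halide, Et2O), 0 °C → rt, then solvent exchange to THF; then 2, Pd(OAc)2 (2 mol %), (Rp,Rp)-1,1′-bis(diphenylphosphino)-2,2′-bis[(S)-α-(dimethylamino)benzyl]ferrocene (MandyPhos-type ligand, C52H50FeN2P2, 2.4 mol %), NaOTf (2 equiv), THF, 60 °C; non-oxidative aqueous work-up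
Reagents that add atoms: none
Why: Oxidative addition of the C–Br bond of 2 to zerovalent palladium, followed by bromide/triflate exchange with NaOTf (NaBr precipitates), should give a cationic aryl complex of divalent palladium that binds the vinyl group of ate complex 5; methyl then shifts from boron to C8 anti to the metal (C8–C9 bond) while C7 bonds to palladium, and reductive elimination forms the C7–C1 bond to ring A. The closest known reaction type is the enantioselective palladium-catalysed conjunctive cross-coupling of vinylboron ate complexes with aryl triflates or halides, run here with methyl as the migrating group. No ring is closed. C8 is the only new stereocenter and is set by the chiral ferrocenyl bisphosphine on palladium, which selects the face of the bound vinyl group; the anti 1,2-shift is stereospecific and the resulting C–B bond is configurationally stable. The step needs the metalate shift to outrun direct Suzuki-type transfer of methyl or vinyl and β-hydride elimination, which the wide-bite-angle bisphosphine, the halide-free cationic palladium centre and the four-coordinate boron of 5 should secure; the silyl ether and methoxy group are inert to 5.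

Step 3
Reactants: 6 (R)-2-[1-(3-methoxy-4-triisopropylsilyloxyphenyl)propan-2-yl]-4,4,5,5-tetramethyl-1,3,2-dioxaborolane
Product: 7 (R)-1-(3-methoxy-4-triisopropylsilyloxyphenyl)propan-2-ol
Conditions: NaBO3·4H2O (5 equiv), THF/H2O (1:1), rt
Reagents that add atoms: sodium perborate tetrahydrate (NaBO3·4H2O), [Na+].[Na+].O[B-]1(O)OO[B-](O)(O)OO1
Why: Stereoretentive oxidation of a secondary alkylboronic ester (1,2-shift of C8 from boron to oxygen on the peroxoborate adduct) should convert (R)-6 into (R)-7 in a weakly basic medium at room temperature that leaves the aryl silyl ether in place.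

Step 4
Reactants: 7 (R)-1-(3-methoxy-4-triisopropylsilyloxyphenyl)propan-2-ol; 8 4-allyl-2,6-dimethoxyphenol
Product: 9 (S)-{4-[2-(4-allyl-2,6-dimethoxyphenoxy)propyl]-2-methoxyphenoxy}triisopropylsilane
Conditions: 8 (1.5 equiv), PPh3 (1.5 equiv), DIAD (1.5 equiv), THF, 0 °C → rt
Reagents that add atoms: none
Why: Mitsunobu etherification, in which phenol 8 (the only free acidic OH, the ring A phenol being silylated) should displace the oxyphosphonium-activated secondary alcohol by SN2 with inversion, turning (R)-C8 into the (S)-C8 aryl ether.

Step 5
Reactants: 9 (S)-{4-[2-(4-allyl-2,6-dimethoxyphenoxy)propyl]-2-methoxyphenoxy}triisopropylsilane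
Product: 10 (S)-4-[2-(4-allyl-2,6-dimethoxyphenoxy)propyl]-2-methoxyphenol (target)
Conditions: TBAF (1.2 equiv), AcOH (1.2 equiv), THF, 0 °C → rt
Reagents that add atoms: none
Why: Fluoride-induced cleavage of the aryl silyl ether (Si–F bond formation), buffered with acetic acid so that the allyl group, the alkyl aryl ether and the C8 stereocenter are untouched.

**Compound list**

1 | 4-bromo-2-methoxyphenol | COc1cc(Br)ccc1O | starting material
2 | (4-bromo-2-methoxyphenoxy)triisopropylsilane | COc1cc(Br)ccc1O[Si](C(C)C)(C(C)C)C(C)C | intermediate
3 | vinylboronic acid pinacol ester | C=CB1OC(C)(C)C(C)(C)O1 | starting material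
4 | methyllithium | [Li]C | starting material
5 | lithium methyl(vinyl)pinacolatoborate (ate complex, not isolated) | [Li+].C=C[B-]1(C)OC(C)(C)C(C)(C)O1 | intermediate
6 | (R)-2-[1-(3-methoxy-4-triisopropylsilyloxyphenyl)propan-2-yl]-4,4,5,5-tetramethyl-1,3,2-dioxaborolane | C[C@@H](B1OC(C)(C)C(C)(C)O1)Cc1ccc(O[Si](C(C)C)(C(C)C)C(C)C)c(OC)c1 | intermediate
7 | (R)-1-(3-methoxy-4-triisopropylsilyloxyphenyl)propan-2-ol | C[C@@H](O)Cc1ccc(O[Si](C(C)C)(C(C)C)C(C)C)c(OC)c1 | intermediate
8 | 4-allyl-2,6-dimethoxyphenol | C=CCc1cc(OC)c(O)c(OC)c1 | starting material
9 | (S)-{4-[2-(4-allyl-2,6-dimethoxyphenoxy)propyl]-2-methoxyphenoxy}triisopropylsilane | C=CCc1cc(OC)c(O[C@@H](C)Cc2ccc(O[Si](C(C)C)(C(C)C)C(C)C)c(OC)c2)c(OC)c1 | intermediate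
10 | (S)-4-[2-(4-allyl-2,6-dimethoxyphenoxy)propyl]-2-methoxyphenol | C=CCc1cc(OC)c(O[C@@H](C)Cc2ccc(O)c(OC)c2)c(OC)c1 | target

**Step count**

Total steps: 5. Longest linear sequence: 5 steps (1 → 2 → 6 → 7 → 9 → 10).

**Steps most likely to fail**

1. Step 2. The small methyl group may migrate too slowly, so that direct Suzuki-type transfer of methyl or vinyl to the aryl–palladium complex competes, or facial discrimination of the bound vinyl group may be insufficient and erode the enantiomeric purity at C8. Fallback (chiral-pool epoxide opening in place of asymmetric catalysis): aryl bromide 2 is converted with Mg turnings in THF into (3-methoxy-4-triisopropylsilyloxyphenyl)magnesium bromide F1. F1 opens commercial (R)-propylene oxide (C[C@@H]1CO1) at the unsubstituted carbon under CuI catalysis (10 mol %, THF, −30 → 0 °C), leaving the stereocenter untouched. A cold dilute HCl quench gives alcohol 7, where the route is rejoined.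

2. Step 4. The activated secondary alcohol may eliminate toward the conjugated propenylarene, or attack by the di-ortho-substituted phenol may be so slow that the reduced azodicarboxylate is alkylated instead. Fallback (sulfonate activation and SN2 displacement): alcohol 7 is treated with MsCl and Et3N in CH2Cl2 at 0 °C to give (R)-1-(3-methoxy-4-triisopropylsilyloxyphenyl)propan-2-yl methanesulfonate F2. F2 is displaced with inversion by phenol 8 and K2CO3 in dry DMF at 50–60 °C to give ether 9, where the route is rejoined.

3. Step 3. The aryl silyl ether may be partly hydrolysed in the basic peroxide medium, giving a mixture of silylated and free phenol. Fallback (full deprotection and chemoselective reprotection): boronate 6 is oxidised with H2O2/NaOH in THF/H2O, and the silyl ether hydrolysis is driven to completion with NaOH in MeOH at 40 °C, giving (R)-4-(2-hydroxypropyl)-2-methoxyphenol F3. F3 is silylated selectively at the phenol, in preference to the hindered secondary alcohol, with TIPSCl (1.05 equiv) and imidazole in CH2Cl2 at 0 °C to return alcohol 7.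

**Further compounds**

F1 | step 2 | (3-methoxy-4-triisopropylsilyloxyphenyl)magnesium bromide | COc1cc([Mg]Br)ccc1O[Si](C(C)C)(C(C)C)C(C)C
F2 | step 4 | (R)-1-(3-methoxy-4-triisopropylsilyloxyphenyl)propan-2-yl methanesulfonate | C[C@@H](OS(C)(=O)=O)Cc1ccc(O[Si](C(C)C)(C(C)C)C(C)C)c(OC)c1
F3 | step 3 | (R)-4-(2-hydroxypropyl)-2-methoxyphenol | C[C@@H](O)Cc1ccc(O)c(OC)c1
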